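In the early minutes L turns into E, with a lag of about 167 s, and E then stands at the charge of L, 100 µM.

Q 20 mM; L 100 µM; time 15 h

    Q + L → E + J (k1 = 0.30 L mol⁻¹ s⁻¹)
    Q + E → J + E, rate k2*[E]*[Q] (k2 = 1.2 L mol⁻¹ s⁻¹)
    J + E → Q + E, rate k3*[E] as long as [J] is above zero (k3 = 0.0023 s⁻¹)
    Q → G (k4 = 8.5 × 10⁻⁵ s⁻¹)

- average number of monomer units in a chain (chains begun, living or dead) at 15 h
- part of the Q that has reacted at 15 h

1. While J lasts, unzipping feeds Q at a steady rate, and growth and the loss to G remove Q with a pseudo-first-order constant 0.738 h⁻¹. The plateau P = 1.12 mM is the level of Q at which feed equals removal. The gap between Q and P closes with a time constant 1.36 h, short against 15 h, so c comes to 94.4%.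

2. P lies below the crossing 1.92 mM, where growth equals unzipping, so on the plateau J shrinks, at 0.343 mM h⁻¹.

3. Upper bound: with no lag, G takes 41.5% of the Q above P, plus the plateau loss, 13.0 mM in total. So dp is 59.0.

4. Lower bound: count the lag as a full delay with no E, in which Q goes on to G. Net of the Q then missing later and of the shorter plateau, G gains 0.150 mM, so dp is 57.5.

5. The forecast gives dp 58 and c 94.4%, holding that “the zero-order depolymerisation holds throughout”. Its dp lies inside the bracket.

The flask gives dp 57.9 and c 94.4%. At 15.0 h it holds Q at 5.61% of its charge, 1.12 mM, level with P. Now take the same flask charged with 8.0 mM of Q. Its J after the climb is about 4.03 mM, and draining at 0.343 mM h⁻¹ that lasts 11.7 h, less than the 15 h run. Read at 15.0 h, that flask holds J at 0.00631% of its charge and Q at 0.386 mM, below P.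

All constants were chosen freely; the result is computed.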